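**Strategy**

The carbocycle is dissected into a three-carbon piece, C6–C7–C8 with C10 attached, and the C5=C9 enone bond of a pyranone that already holds C1, O2, C3 and the C4 carbonyl. A single phosphine-catalysed allenoate [3+2] annulation forms C8–C9 and C5–C6, closes the cyclopentene ring and sets C9 by attack anti to the pseudoaxial acyloxy group on the C1 acetal, the structural feature the step exploits. Its precursor is the S-configured 6-acyloxy-2H-pyran-3(6H)-one that already bears the target's 3-acetoxy-3-methylbutanoyl group on O1, so the chirality-relaying acetal is never reopened and every later step is free of ester-cleaving hydrides.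

Key step: step 5

Assumption 1: atom labels follow the iridoid skeleton (C1 acetal, O2, C3, C4, ring-fusion C5 and C9, carbocycle C6 to C8, C10 on C8, C11 on C4).
Assumption 2: the (S)-enantiomer of benzotetramisole is taken to give the S acylal in step 3; should the sense prove opposite, its antipode is used.

**Route**

Step 1
Reactants: 1 furfuryl alcohol
Product: 2 6-hydroxy-2H-pyran-3(6H)-one (racemic lactol)
Conditions: mCPBA, CH2Cl2, 0 °C → rt
Reagents that add atoms: mCPBA, OOC(=O)c1cccc(Cl)c1
Why: Achmatowicz oxidative ring expansion, in which peracid oxidation of the furan, opening to the cis-enedione and recyclisation through the carbinol oxygen should give the pyranone hemiacetal, racemic because its acetal carbon epimerises by ring–chain tautomerism.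

Step 2
Reactants: 3 3-hydroxy-3-methylbutanoic acid
Product: 5 3-acetoxy-3-methylbutanoic acid, via acetic 3-acetoxy-3-methylbutanoic anhydride 4 (not isolated)
Conditions: AcCl (excess), neat, 0 °C → rt; then H2O, THF
Reagents that add atoms: acetyl chloride, CC(Cl)=O
Why: Base-free O-acetylation of the tertiary alcohol by an acyl chloride, which avoids β-lactone formation and β-elimination, while the carboxyl group is acylated too and the mixed anhydride is hydrolysed at its less hindered acetyl carbonyl on work-up.

Step 3
Reactants: 2 6-hydroxy-2H-pyran-3(6H)-one; 5 3-acetoxy-3-methylbutanoic acid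
Product: 7 (S)-6-[(3-acetoxy-3-methylbutanoyl)oxy]-2H-pyran-3(6H)-one, via 3-acetoxy-3-methylbutanoic anhydride 6 (not isolated)
Conditions: 5 (2.4 equiv), DCC, CH2Cl2, 0 °C, filter; then 2, (S)-benzotetramisole (5 mol %), iPr2NEt, CHCl3, 0 °C
Reagents that add atoms: none
Why: Isothiourea-catalysed enantioselective acyl transfer run as a dynamic kinetic resolution, in which the lactol enantiomers interconvert through the open hydroxy-enedione under the amine base while the chiral acyl-isothiouronium ion acylates one of them faster, so the single acetal stereocentre (S) is set by the catalyst.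

Step 4
Reactants: 8 allyl (triphenylphosphoranylidene)acetate
Product: 9 allyl buta-2,3-dienoate
Conditions: AcCl, Et3N, CH2Cl2, 0 °C → rt
Reagents that add atoms: acetyl chloride, CC(Cl)=O
Why: Wittig olefination of ketene, generated in the flask from acetyl chloride and Et3N, by the stabilised ylide should give the 2,3-dienoate directly with loss of Ph3PO.

Step 5
Reactants: 7 (S)-6-[(3-acetoxy-3-methylbutanoyl)oxy]-2H-pyran-3(6H)-one; 9 allyl buta-2,3-dienoate
Product: 10 allyl (1S,4aS,7aS)-1-[(3-acetoxy-3-methylbutanoyl)oxy]-4-oxo-1,3,4,4a,5,7a-hexahydrocyclopenta[c]pyran-7-carboxylate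
Conditions: PPh3 (10 mol %), toluene, 110 °C, slow addition of 9
Reagents that add atoms: none
Why: PPh3 adds to the central allene carbon of 9 to give a 1,3-zwitterion whose ester-bearing carbon (future C8) adds to the enone β-carbon C9, the resulting C5 enolate then attacks the terminal carbon of the vinylphosphonium unit (future C6), and a proton shift with loss of PPh3 leaves the C7=C8 enoate. The closest known reaction type is the Lu phosphine-catalysed allenoate–enone [3+2] annulation, already practised on 6-acyloxy-2H-pyran-3(6H)-ones. The one ring formed, the cyclopentene, is closed by the second bond (C5–C6), formally a 5-endo-trig addition of an exocyclic enolate to the vinylphosphonium that is best regarded as the completing step of a stepwise [3+2] cycloaddition. C9 is set by the C1 acetal centre, whose acyloxy group is pseudoaxial (anomeric effect) and screens its own face so that the zwitterion arrives anti to it and H-9 ends cis to O1; C5 follows from C9 because the three-atom bridge can only reach the same face, which gives the cis ring fusion. The step needs α-regiochemistry (ester carbon to C9) and anti facial selectivity: the first is the normal outcome for an unsubstituted allenoate with PPh3 and a cyclic enone, the second is secured by the resident C1 substituent.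

Step 6
Reactants: 10 allyl ester cycloadduct
Product: 11 (1S,4aS,7aS)-1-[(3-acetoxy-3-methylbutanoyl)oxy]-4-oxo-1,3,4,4a,5,7a-hexahydrocyclopenta[c]pyran-7-carboxylic acid
Conditions: Pd(PPh3)4 (3 mol %), N-methylaniline, THF, rt
Reagents that add atoms: none
Why: Tsuji–Trost deallylation, in which zerovalent palladium ionises only the allyl ester to a π-allyl complex that the weakly nucleophilic aniline intercepts, should free the acid without base or hydride and leave ketone, acylal and tertiary acetate untouched.

Step 7
Reactants: 11 C10 carboxylic acid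
Product: 13 C10 aldehyde (4-keto enal; C7=C8 retained), via C10 acid chloride 12 (not isolated)
Conditions: 1-chloro-N,N,2-trimethylprop-1-en-1-amine, CH2Cl2, 0 °C; then Pd(PPh3)4 (2 mol %), Bu3SnH (slow addition), toluene, rt
Reagents that add atoms: none
Why: The α-chloroenamine converts the acid into its chloride under neutral conditions, and palladium-catalysed tin hydride reduction of acyl chlorides (oxidative addition into C–Cl, hydride transfer from tin, reductive elimination) should stop at the aldehyde without touching ketone, esters or the conjugated alkene.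

Step 8
Reactants: 13 C10 aldehyde
Product: 14 4-keto C10 allylic alcohol
Conditions: NaBH(OAc)3, toluene, 60 °C
Reagents that add atoms: none
Why: Chemoselective carbonyl reduction by NaBH(OAc)3, a weak hydride donor that reduces aldehydes 1,2 but leaves ketones and esters alone, should give the allylic alcohol with the C4 ketone, the acylal and the tertiary acetate intact.

Step 9
Reactants: 14 4-keto C10 allylic alcohol
Product: 15 4-keto 7,8-epoxy C10 alcohol (oxirane oxygen cis to H-9)
Conditions: VO(acac)2 (3 mol %), tBuOOH, CH2Cl2, 0 °C → rt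
Reagents that add atoms: tert-butyl hydroperoxide, CC(C)(C)OO
Why: Hydroxyl-directed VO(acac)2/tBuOOH epoxidation of an allylic alcohol, in which the vanadate ester of O10 delivers oxygen to C7=C8 on the open convex face of the cis-fused bicycle (the face of H-5 and H-9, the pyran ring folding over the other), so that the oxirane oxygen, the future C8 hydroxyl, ends cis to H-9 and the ketone suffers no Baeyer–Villiger oxidation.

Step 10
Reactants: 15 4-keto 7,8-epoxy C10 alcohol; 16 isovaleric acid
Product: 17 4-keto 7-O-isovaleryl 8,10-diol (O7 trans to H-9; 8-OH cis to H-9)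
Conditions: Ti(OiPr)4, 16, CH2Cl2, rt
Reagents that add atoms: none
Why: Ti(OiPr)4-mediated C3-selective opening of a 2,3-epoxy alcohol by a carboxylic acid, in which titanium bound to O10 and the oxirane oxygen activates the epoxide and isovalerate attacks the less substituted C7 in SN2 fashion from the face opposite the oxirane, so C7 is inverted to the trans 7-acyloxy-8-hydroxy pattern while the C8–O bond and its configuration are kept.

Step 11
Reactants: 17 4-keto 7-O-isovaleryl 8,10-diol
Product: 18 4-keto 7,10-di-O-isovaleryl 8-ol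
Conditions: isovaleric anhydride, Et3N, DMAP (cat.), CH2Cl2, 0 °C
Reagents that add atoms: isovaleric anhydride, CC(C)CC(=O)OC(=O)CC(C)C
Why: DMAP-catalysed acylation by the anhydride should esterify the primary C10 hydroxyl (and re-esterify O7 should any 7-to-10 acyl shift have occurred) while the hindered tertiary C8 hydroxyl does not react at 0 °C.

Step 12
Reactants: 18 4-keto 7,10-di-O-isovaleryl 8-ol
Product: 19 C5=C6 enone (8-OH free)
Conditions: IBX (3 equiv), DMSO/fluorobenzene, 70 °C
Reagents that add atoms: none
Why: IBX dehydrogenation of a ketone through its enol, in which enolisation toward C3 is unproductive because the next atom is the ring oxygen, and from the C5 enol the oxidant should remove the accessible H-6 and not H-9 (tertiary, flanked by the C1 acyloxy and C8 groups), so the transient C5 stereocentre disappears and C5=C6 results.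

Step 13
Reactants: 19 C5=C6 enone
Product: 20 8-O-trimethylsilyl enone
Conditions: N-(trimethylsilyl)imidazole, CH2Cl2, rt
Reagents that add atoms: N-(trimethylsilyl)imidazole, C[Si](C)(C)n1ccnc1
Why: Silylation with a neutral silyl donor that does not enolise the ketone caps the tertiary C8 hydroxyl, so that no alkoxide able to trigger acyl migration can form in the next step.

Step 14
Reactants: 20 8-O-trimethylsilyl enone
Product: 21 C4 dienyl triflate (C3=C4 and C5=C6)
Conditions: KN(SiMe3)2, PhNTf2, THF, −78 °C
Reagents that add atoms: N-phenylbis(trifluoromethanesulfonimide), O=S(=O)(N(c1ccccc1)S(=O)(=O)C(F)(F)F)C(F)(F)F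
Why: Enol triflate formation by kinetic α′-deprotonation of the enone at C3 and O-sulfonylation of the cross-conjugated dienolate; the ketone is several pK units more acidic than any ester α-position, so the esters and the β-acetoxy ester should survive at this temperature.

Step 15
Reactants: 21 C4 dienyl triflate; 22 (tributylstannyl)methanol
Product: 23 C11 alcohol (8-O-trimethylsilyl)
Conditions: Pd(PPh3)4 (10 mol %), LiCl, 1,4-dioxane, 80 °C
Reagents that add atoms: none
Why: Stille coupling (oxidative addition of zerovalent palladium into the alkenyl C–OTf bond, chloride-assisted transfer of the oxygen-activated hydroxymethyl group from tin, reductive elimination) should install C11 as the free alcohol, which unlike an ester is not ionised by the catalyst.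

Step 16
Reactants: 23 C11 alcohol
Product: 24 C11 acetate (8-O-trimethylsilyl)
Conditions: Ac2O, pyridine, DMAP (cat.), CH2Cl2, 0 °C
Reagents that add atoms: acetic anhydride, CC(=O)OC(C)=O
Why: Pyridine/DMAP-mediated acetylation of the primary allylic alcohol, the only free hydroxyl present since O8 is still silylated.

Step 17
Reactants: 24 C11 acetate
Product: 25 target CNP0331701.2
Conditions: HF·pyridine, pyridine, THF, 0 °C
Reagents that add atoms: none
Why: Fluoride-induced cleavage of the trimethylsilyl ether (Si–F bond formation) under pyridine-buffered conditions should free the C8 hydroxyl without ionising the dienyl acylal or the allylic esters.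

**Compound list**

1 | furfuryl alcohol (furan-2-ylmethanol) | OCc1ccco1 | starting material
2 | 6-hydroxy-2H-pyran-3(6H)-one, racemic lactol | O=C1COC(O)C=C1 | intermediate
3 | 3-hydroxy-3-methylbutanoic acid | CC(C)(O)CC(O)=O | starting material
4 | acetic 3-acetoxy-3-methylbutanoic anhydride | CC(=O)OC(C)(C)CC(=O)OC(C)=O | intermediate (not isolated)
5 | 3-acetoxy-3-methylbutanoic acid | CC(=O)OC(C)(C)CC(O)=O | intermediate
6 | 3-acetoxy-3-methylbutanoic anhydride | CC(=O)OC(C)(C)CC(=O)OC(=O)CC(C)(C)OC(C)=O | intermediate (not isolated)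
7 | (S)-6-[(3-acetoxy-3-methylbutanoyl)oxy]-2H-pyran-3(6H)-one, annulation precursor | O=C1CO[C@@H](OC(=O)CC(C)(C)OC(C)=O)C=C1 | intermediate
8 | allyl (triphenylphosphoranylidene)acetate | C=CCOC(=O)C=P(c1ccccc1)(c1ccccc1)c1ccccc1 | starting material
9 | allyl buta-2,3-dienoate | C=C=CC(=O)OCC=C | intermediate
10 | allyl (1S,4aS,7aS)-1-[(3-acetoxy-3-methylbutanoyl)oxy]-4-oxo-1,3,4,4a,5,7a-hexahydrocyclopenta[c]pyran-7-carboxylate; cis-fused, O1, H-5 and H-9 on one face, C7=C8, C10 as allyl ester | O=C1CO[C@@H](OC(=O)CC(C)(C)OC(C)=O)[C@H]2[C@@H]1CC=C2C(=O)OCC=C | intermediate (annulation product)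
11 | C10 carboxylic acid corresponding to 10 | O=C1CO[C@@H](OC(=O)CC(C)(C)OC(C)=O)[C@H]2[C@@H]1CC=C2C(O)=O | intermediate
12 | C10 acid chloride of 11 | O=C1CO[C@@H](OC(=O)CC(C)(C)OC(C)=O)[C@H]2[C@@H]1CC=C2C(Cl)=O | intermediate (not isolated)
13 | C10 aldehyde (4-keto enal, C7=C8) | O=C1CO[C@@H](OC(=O)CC(C)(C)OC(C)=O)[C@H]2[C@@H]1CC=C2C=O | intermediate
14 | 4-keto C10 allylic alcohol (C7=C8) | O=C1CO[C@@H](OC(=O)CC(C)(C)OC(C)=O)[C@H]2[C@@H]1CC=C2CO | intermediate
15 | 4-keto 7,8-epoxide with free C10 hydroxyl, oxirane oxygen on the face of H-9 | O=C1CO[C@@H](OC(=O)CC(C)(C)OC(C)=O)[C@H]2[C@@H]1C[C@@H]3O[C@]23CO | intermediate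
16 | isovaleric acid (3-methylbutanoic acid) | CC(C)CC(O)=O | starting material
17 | 4-keto 7-O-isovaleryl 8,10-diol; O7 trans to H-9, 8-OH cis to H-9 | O=C1CO[C@@H](OC(=O)CC(C)(C)OC(C)=O)[C@H]2[C@@H]1C[C@@H](OC(=O)CC(C)C)[C@@]2(O)CO | intermediate
18 | 4-keto 7,10-di-O-isovaleryl 8-ol | O=C1CO[C@@H](OC(=O)CC(C)(C)OC(C)=O)[C@H]2[C@@H]1C[C@@H](OC(=O)CC(C)C)[C@@]2(O)COC(=O)CC(C)C | intermediate
19 | 4-oxo C5=C6 enone, 8-OH free | O=C1CO[C@@H](OC(=O)CC(C)(C)OC(C)=O)[C@H]2C1=C[C@@H](OC(=O)CC(C)C)[C@@]2(O)COC(=O)CC(C)C | intermediate
20 | 8-O-trimethylsilyl ether of 19 | O=C1CO[C@@H](OC(=O)CC(C)(C)OC(C)=O)[C@H]2C1=C[C@@H](OC(=O)CC(C)C)[C@@]2(O[Si](C)(C)C)COC(=O)CC(C)C | intermediate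
21 | C4 trifluoromethanesulfonyloxy 3,5-diene, 8-O-trimethylsilyl | FC(F)(F)S(=O)(=O)OC1=CO[C@@H](OC(=O)CC(C)(C)OC(C)=O)[C@H]2C1=C[C@@H](OC(=O)CC(C)C)[C@@]2(O[Si](C)(C)C)COC(=O)CC(C)C | intermediate
22 | (tributylstannyl)methanol | CCCC[Sn](CCCC)(CCCC)CO | starting material
23 | C11 alcohol (4-hydroxymethyl 3,5-diene), 8-O-trimethylsilyl | OCC1=CO[C@@H](OC(=O)CC(C)(C)OC(C)=O)[C@H]2C1=C[C@@H](OC(=O)CC(C)C)[C@@]2(O[Si](C)(C)C)COC(=O)CC(C)C | intermediate
24 | C11 acetate, 8-O-trimethylsilyl | CC(=O)OCC1=CO[C@@H](OC(=O)CC(C)(C)OC(C)=O)[C@H]2C1=C[C@@H](OC(=O)CC(C)C)[C@@]2(O[Si](C)(C)C)COC(=O)CC(C)C | intermediate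
25 | (1S,6R,7S,7aS)-4-(acetoxymethyl)-1-[(3-acetoxy-3-methylbutanoyl)oxy]-7-hydroxy-7-{[(3-methylbutanoyl)oxy]methyl}-1,6,7,7a-tetrahydrocyclopenta[c]pyran-6-yl 3-methylbutanoate (CNP0331701.2) | CC(=O)OCC1=CO[C@@H](OC(=O)CC(C)(C)OC(C)=O)[C@H]2C1=C[C@@H](OC(=O)CC(C)C)[C@@]2(O)COC(=O)CC(C)C | target

**Step count and risk**

Total step count: 17. Longest linear sequence: 15 steps (steps 1, 3 and 5 to 17, from furfuryl alcohol).

Steps most likely to fail:

Step 5. What may go wrong: base-triggered loss of the acyloxy group from 7 (ionisation toward the 3-oxidopyrylium), weaker facial shielding by an acyl group less bulky than a pivalate, or oligomerisation of the allenoate. Fallback: set out from lactol 2 and acylate it under the conditions of step 3 with pivalic anhydride to give (S)-6-pivaloyloxy-2H-pyran-3(6H)-one F1. The PPh3 annulation with 9 then gives the pivalate cycloadduct F2. Only afterwards is the anomeric ester exchanged by Lewis-acid-promoted trans-acylation (TMSOTf, excess 5, CH2Cl2, −40 °C) through the C1 oxocarbenium ion, which should be captured axially and anti to C8. The route is rejoined at 10.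

Step 12. What may go wrong: hydrogen loss toward C9 instead of C6, oxidation next to the ring oxygen at C3, or thermal erosion of the acylal in hot DMSO. Fallback: set out from 18 and cap the C8 hydroxyl with N-(trimethylsilyl)imidazole to give the 8-O-trimethylsilyl ketone F3. Kinetic deprotonation away from the ring oxygen (LiN(SiMe3)2, Me3SiCl, THF, −78 °C) gives the C4–C5 trimethylsilyl enol ether F4. NBS converts this into the 5-bromo ketone F5, bromine entering on the convex face, cis to H-9. DBU then removes HBr; anti elimination can use only a C6 hydrogen because H-9 is syn to bromine. The route is rejoined at 20.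

Step 15. What may go wrong: the slow transfer of an sp3 carbon from tin needs heat, during which zerovalent palladium may ionise the doubly allylic C7 isovalerate or acyloxy groups may be lost from the dienyl acylal. Fallback: set out from 21 and carry out a reductive carbonylation (Pd(PPh3)4, CO at 1 atm, Bu3SnH added slowly, THF, 50 °C) to the C11 dienal F6. Luche reduction (NaBH4, CeCl3·7H2O, MeOH, −78 °C) then gives the allylic alcohol, and the route is rejoined at 23.

**Further compounds**

F1 | step 5 | (S)-6-pivaloyloxy-2H-pyran-3(6H)-one | O=C1CO[C@@H](OC(=O)C(C)(C)C)C=C1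
F2 | step 5 | allyl (1S,4aS,7aS)-4-oxo-1-pivaloyloxy-1,3,4,4a,5,7a-hexahydrocyclopenta[c]pyran-7-carboxylate (pivalate cycloadduct) | O=C1CO[C@@H](OC(=O)C(C)(C)C)[C@H]2[C@@H]1CC=C2C(=O)OCC=C
F3 | step 12 | 8-O-trimethylsilyl ether of ketone 18 | O=C1CO[C@@H](OC(=O)CC(C)(C)OC(C)=O)[C@H]2[C@@H]1C[C@@H](OC(=O)CC(C)C)[C@@]2(O[Si](C)(C)C)COC(=O)CC(C)C
F4 | step 12 | C4–C5 trimethylsilyl enol ether of F3 | C[Si](C)(C)OC=1CO[C@@H](OC(=O)CC(C)(C)OC(C)=O)[C@H]2C=1C[C@@H](OC(=O)CC(C)C)[C@@]2(O[Si](C)(C)C)COC(=O)CC(C)C
F5 | step 12 | 5-bromo ketone, bromine cis to H-9, 8-O-trimethylsilyl | O=C1CO[C@@H](OC(=O)CC(C)(C)OC(C)=O)[C@H]2[C@]1(Br)C[C@@H](OC(=O)CC(C)C)[C@@]2(O[Si](C)(C)C)COC(=O)CC(C)C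
F6 | step 15 | C11 dienal (4-formyl 3,5-diene), 8-O-trimethylsilyl | O=CC1=CO[C@@H](OC(=O)CC(C)(C)OC(C)=O)[C@H]2C1=C[C@@H](OC(=O)CC(C)C)[C@@]2(O[Si](C)(C)C)COC(=O)CC(C)C
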